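**Plan** (lactone numbering: O1, C2(=O), C3=C4, C5(O-acyl), C6; propenyl C1'–C3'; acyl chain C1''–C12'')

- Enabling feature: C5 and C6 each carry one oxygen and one sp2 CH (C4 of the ring alkene, C1' of the propenyl group), threo to each other. Without C2–C3 the core C4–C5–C6–C1' is locally C2-symmetric: (2E,4S,5S,6E)-octa-2,6-diene-4,5-diol, i.e. L-tartaric acid with its carboxyl carbons turned into C4 and C1'. Its two OH groups are homotopic.
- Cuts, in retrosynthetic order: C3=C4 (relay ring-closing metathesis, last step); the ester bonds O5–C1'' and O1–C2; the two C=C bonds of the diol arms (double ethylidenation of L-tartraldehyde acetonide); in the acid C2''=C3'' (HWE), C4''=C5'' (Wittig) and C7''–C8'' (Cu-catalysed coupling).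
- Forward: diol → mono-ester with a relay-armed enoate → second ester with the complete dienoic acid → lactone ring closed last under neutral conditions, so the base-labile 5-acyloxy-dihydropyranone never meets base and no protecting group is used.
- Stereochemistry: C5 and C6 from L-tartrate (commercial L-threitol acetonide); C6'' from (R)-3-bromo-2-methylpropan-1-ol; E alkenes from Takai–Utimoto, Wittig and HWE reactions; the ring alkene is Z by ring size.
- Why not a plain acrylate: an external Ru carbene could not tell the two propenyl arms apart, so the catalyst is delivered from the ester that becomes C2–C3 (relay).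

Key step: step 11

**Step 1**
Reactants: 1 (4S,5S)-2,3-O-isopropylidene-L-threitol; 2 1,1-diiodoethane (two molecules are consumed, one per formyl group)
Product: 4 (4S,5S)-2,2-dimethyl-4,5-di[(1E)-prop-1-en-1-yl]-1,3-dioxolane, via tartraldehyde acetonide 3 (not isolated)
Conditions: IBX, EtOAc, 75 °C; filter, concentrate; then CrCl2 (excess), 2 (2.2–3 equiv), THF, 0 °C to rt
Reagents that add atoms: 1,1-diiodoethane (the second molecule, for the second formyl group), CC(I)I
Why: IBX oxidises both primary alcohols under neutral conditions to the C2-symmetric dialdehyde, and Takai–Utimoto ethylidenation (gem-dichromium reagent from 2 and CrCl2, one molecule of 2 per formyl group) should turn each formyl group into an (E)-propenyl group without base, so the two tartrate-derived stereocentres, which stay trans on the dioxolane, are not epimerised.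

**Step 2**
Reactants: 4 (4S,5S)-2,2-dimethyl-4,5-di[(1E)-prop-1-en-1-yl]-1,3-dioxolane
Product: 5 (2E,4S,5S,6E)-octa-2,6-diene-4,5-diol
Conditions: 2 M HCl, THF/H2O, rt to 40 °C
Reagents that add atoms: none
Why: Acid-catalysed acetal hydrolysis proceeds through the oxocarbenium ion at the acetal carbon, so the C–O bonds at the stereocentres are not broken and the C2-symmetric bis-allylic diol should be released with both stereocentres and both E alkenes unchanged.

**Step 3**
Reactants: 6 hex-5-enal; 7 malonic acid
Product: 8 (2E)-octa-2,7-dienoic acid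
Conditions: pyridine, piperidine (cat.), rt to 80 °C
Reagents that add atoms: none
Why: Knoevenagel–Doebner condensation with decarboxylation should give the conjugated (E)-acid and so installs in one operation the relay chain, a terminal alkene five carbons away from the enoate.

**Step 4**
Reactants: 5 (2E,4S,5S,6E)-octa-2,6-diene-4,5-diol (3 equiv); 8 (2E)-octa-2,7-dienoic acid
Product: 9 (2E,4S,5S,6E)-5-hydroxyocta-2,6-dien-4-yl (2E)-octa-2,7-dienoate
Conditions: DIC, DMAP (cat.), CH2Cl2, 0 °C to rt; excess 5 recovered
Reagents that add atoms: none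
Why: Steglich esterification; because the two hydroxyl groups of C2-symmetric 5 are homotopic, either one gives the same mono-ester, acyl migration in 9 is degenerate, and only over-acylation has to be held back, which the excess of recoverable diol does.

**Step 5**
Reactants: 10 (R)-3-bromo-2-methylpropan-1-ol; 11 pentylmagnesium bromide
Product: 12 (S)-2-methyloctan-1-ol
Conditions: 11 (3 equiv), Li2CuCl4 (5 mol %), THF, −78 °C to rt; aq. NH4Cl
Reagents that add atoms: none
Why: Copper-catalysed sp3–sp3 coupling of a Grignard reagent with a primary bromide (Kochi type); the first equivalent of 11 only forms the alkoxide, the stereocentre is not involved, and its descriptor changes from R to S solely through the CIP priorities.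

**Step 6**
Reactants: 12 (S)-2-methyloctan-1-ol
Product: 13 (S)-2-methyloctanal
Conditions: TEMPO (cat.), PhI(OAc)2, CH2Cl2, rt; used crude at once
Reagents that add atoms: none
Why: Oxoammonium-mediated (TEMPO/PhI(OAc)2) oxidation stops at the aldehyde under non-basic conditions, so the α-methyl stereocentre should not epimerise.

**Step 7**
Reactants: 13 (S)-2-methyloctanal; 14 2-(triphenyl-λ5-phosphanylidene)propanal
Product: 15 (2E,4S)-2,4-dimethyldec-2-enal
Conditions: toluene, 80 °C
Reagents that add atoms: none
Why: Wittig reaction with the formyl-stabilised ylide should give the trisubstituted (E)-enal under thermodynamic control, and the ylide is too weakly basic to enolise 13.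

**Step 8**
Reactants: 15 (2E,4S)-2,4-dimethyldec-2-enal; 16 triethyl phosphonoacetate
Product: 17 ethyl (2E,4E,6S)-4,6-dimethyldodeca-2,4-dienoate
Conditions: LiCl, DBU, MeCN, 0 °C to rt
Reagents that add atoms: none
Why: Horner–Wadsworth–Emmons reaction under Masamune–Roush conditions should give the (2E)-enoate, and the mild amine base leaves the γ-stereocentre of the enal untouched.

**Step 9**
Reactants: 17 ethyl (2E,4E,6S)-4,6-dimethyldodeca-2,4-dienoate
Product: 18 (2E,4E,6S)-4,6-dimethyldodeca-2,4-dienoic acid
Conditions: LiOH, THF/MeOH/H2O, rt; then 1 M HCl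
Reagents that add atoms: lithium hydroxide, [Li+].[OH-]
Why: Saponification of the ethyl ester (BAc2); the stereocentre is ε to the carboxylate and both E alkenes are conjugated, so neither should change.

**Step 10**
Reactants: 9 (2E,4S,5S,6E)-5-hydroxyocta-2,6-dien-4-yl (2E)-octa-2,7-dienoate; 18 (2E,4E,6S)-4,6-dimethyldodeca-2,4-dienoic acid
Product: 19 (2E,4S,5S,6E)-5-{[(2E)-octa-2,7-dienoyl]oxy}octa-2,6-dien-4-yl (2E,4E,6S)-4,6-dimethyldodeca-2,4-dienoate
Conditions: DIC, DMAP, CH2Cl2, 0 °C to rt
Reagents that add atoms: none
Why: Steglich esterification of the one remaining hydroxyl group; no regiochemical question is left, a 1,2-acyl shift before coupling would be degenerate, and the remote C6'' stereocentre is not at risk.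

**Step 11**
Reactants: 19 (2E,4S,5S,6E)-5-{[(2E)-octa-2,7-dienoyl]oxy}octa-2,6-dien-4-yl (2E,4E,6S)-4,6-dimethyldodeca-2,4-dienoate
Product: 20 (2S,3S)-6-oxo-2-[(1E)-prop-1-en-1-yl]-3,6-dihydro-2H-pyran-3-yl (2E,4E,6S)-4,6-dimethyldodeca-2,4-dienoate (target, CNP0240957.1; pyran positions 2 and 3 are C6 and C5 of the lactone numbering)
Conditions: Hoveyda–Grubbs 2nd-generation catalyst (5 mol %), 1,4-benzoquinone (10 mol %), CH2Cl2 (2 mM), 40 °C, argon sparge
Reagents that add atoms: none
Why: Relay ring-closing metathesis: the Ru alkylidene enters 19 at its only monosubstituted alkene (the terminus of the octadienoyl group), closes onto the enoate C=C with loss of cyclopentene and is thereby placed on the carbon that becomes C3, from where [2+2]/retro-[2+2] with the propenyl group on C5 forms C3=C4 and expels Ru=CHMe, which returns to the relay terminus of the next molecule with loss of propene. The closest known reaction types are relay RCM and the RCM of acrylates of alkenyl carbinols to 5,6-dihydropyran-2-ones. The one ring formed is the six-membered lactone, closed by olefin metathesis at C3=C4, and the ring size forces the Z geometry. No stereocentre is formed: C5 and C6 come unchanged from 1, C6'' from 10, and the C6 propenyl group should keep the E geometry set in step 1 because no carbene needs to be loaded on it. The step needs site selectivity between the two propenyl groups, which were homotopic in 5 and differ in 19 only by the ester on the neighbouring oxygen; it is secured by delivering the carbene intramolecularly through the relay (terminal alkene against E-1,2-disubstituted allylic-ester alkenes) and by the kinetic preference for the six-membered lactone over the butenolide that closure onto the C6 propenyl group would give. The conjugated, trisubstituted dienoate is a poor metathesis partner, and the neutral conditions keep the 5-acyloxy-dihydropyranone from eliminating to the 2-pyranone.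

**Compound list**

1 | (4S,5S)-2,3-O-isopropylidene-L-threitol | OC[C@@H]1OC(C)(C)O[C@H]1CO | starting material
2 | 1,1-diiodoethane | CC(I)I | starting material
3 | (4R,5R)-2,2-dimethyl-1,3-dioxolane-4,5-dicarbaldehyde (tartraldehyde acetonide) | O=C[C@@H]1OC(C)(C)O[C@H]1C=O | intermediate
4 | (4S,5S)-2,2-dimethyl-4,5-di[(1E)-prop-1-en-1-yl]-1,3-dioxolane | C/C=C/[C@@H]1OC(C)(C)O[C@H]1/C=C/C | intermediate
5 | (2E,4S,5S,6E)-octa-2,6-diene-4,5-diol | C/C=C/[C@H](O)[C@@H](O)/C=C/C | intermediate
6 | hex-5-enal | C=CCCCC=O | starting material
7 | malonic acid | OC(=O)CC(=O)O | starting material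
8 | (2E)-octa-2,7-dienoic acid | C=CCCC/C=C/C(=O)O | intermediate
9 | (2E,4S,5S,6E)-5-hydroxyocta-2,6-dien-4-yl (2E)-octa-2,7-dienoate | C/C=C/[C@H](OC(=O)/C=C/CCCC=C)[C@@H](O)/C=C/C | intermediate
10 | (R)-3-bromo-2-methylpropan-1-ol | OC[C@@H](C)CBr | starting material
11 | pentylmagnesium bromide | CCCCC[Mg]Br | starting material
12 | (S)-2-methyloctan-1-ol | OC[C@@H](C)CCCCCC | intermediate
13 | (S)-2-methyloctanal | O=C[C@@H](C)CCCCCC | intermediate
14 | 2-(triphenyl-λ5-phosphanylidene)propanal | CC(C=O)=P(c1ccccc1)(c1ccccc1)c1ccccc1 | starting material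
15 | (2E,4S)-2,4-dimethyldec-2-enal | O=C/C(C)=C/[C@@H](C)CCCCCC | intermediate
16 | triethyl phosphonoacetate | CCOC(=O)CP(=O)(OCC)OCC | starting material
17 | ethyl (2E,4E,6S)-4,6-dimethyldodeca-2,4-dienoate | CCOC(=O)/C=C/C(C)=C/[C@@H](C)CCCCCC | intermediate
18 | (2E,4E,6S)-4,6-dimethyldodeca-2,4-dienoic acid | OC(=O)/C=C/C(C)=C/[C@@H](C)CCCCCC | intermediate
19 | (2E,4S,5S,6E)-5-{[(2E)-octa-2,7-dienoyl]oxy}octa-2,6-dien-4-yl (2E,4E,6S)-4,6-dimethyldodeca-2,4-dienoate | C/C=C/[C@H](OC(=O)/C=C/CCCC=C)[C@@H](OC(=O)/C=C/C(C)=C/[C@@H](C)CCCCCC)/C=C/C | intermediate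
20 | (2S,3S)-6-oxo-2-[(1E)-prop-1-en-1-yl]-3,6-dihydro-2H-pyran-3-yl (2E,4E,6S)-4,6-dimethyldodeca-2,4-dienoate | C/C=C/[C@@H]1OC(=O)C=C[C@@H]1OC(=O)/C=C/C(C)=C/[C@@H](C)CCCCCC | target

**Totals**

Total step count: 11. Longest linear sequence: 7 steps (10 → 12 → 13 → 15 → 17 → 18 → 19 → 20; steps 5–11).

**Steps most likely to fail**

1. Step 11. The relay may fail to outrun direct loading of the catalyst on either propenyl group, which would scramble the E geometry or truncate the C6 propenyl group. Closure through the C6 propenyl group to the butenolide, or decay of the ester-substituted carbene before it cyclises, are the other failure paths. The fallback sets out from 5 (and uses 18) and comes back at 20. Excess 5 is mono-acylated with acrylic acid (DIC, DMAP) to (2E,4S,5S,6E)-5-hydroxyocta-2,6-dien-4-yl prop-2-enoate F1. Ring-closing metathesis of F1 (Hoveyda–Grubbs II, CH2Cl2, 40 °C) should be steered to the propenyl group next to the free hydroxyl, because a free allylic OH accelerates carbene loading while the other propenyl group is a slower allylic ester. It should give (5S,6S)-5-hydroxy-6-[(1E)-prop-1-en-1-yl]-5,6-dihydro-2H-pyran-2-one F2 with loss of propene. Steglich esterification of F2 with 18 at 0 °C (short time, little DMAP, to avoid elimination) then gives 20.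

2. Step 1. E selectivity in the double ethylidenation may be incomplete, and dialdehyde 3 may hydrate or oligomerise during telescoping. An E,Z isomer matters because the arms are homotopic: it would place a Z-propenyl group on C6 in half of the molecules derived from it, so it must be removed at 4 or 5. The fallback sets out from 3 and comes back at 5, with the geometry set by alkyne reduction instead of olefination. Homologation of 3 with dimethyl (1-diazo-2-oxopropyl)phosphonate (K2CO3, MeOH) gives (4S,5S)-4,5-diethynyl-2,2-dimethyl-1,3-dioxolane F3. Double deprotonation (n-BuLi) and methylation (MeI) gives (4S,5S)-2,2-dimethyl-4,5-di(prop-1-yn-1-yl)-1,3-dioxolane F4. Acid hydrolysis gives (4S,5S)-octa-2,6-diyne-4,5-diol F5. Red-Al in THF should reduce both propargylic alcohols by alkoxide-directed trans-hydroalumination to 5 with E geometry only.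

3. Step 10. Acyl transfer of the conjugated dienoic acid to the hindered allylic hydroxyl beside an acyloxy group may be slow, so that rearrangement of the activated acid to the N-acylurea or base-induced deconjugation of the relay enoate takes over. The fallback sets out from 9 (and uses 15) and comes back at 19, building the dienoate on the substrate. Steglich coupling of 9 with the small (diethoxyphosphoryl)acetic acid gives (2E,4S,5S,6E)-5-{[(2E)-octa-2,7-dienoyl]oxy}octa-2,6-dien-4-yl 2-(diethoxyphosphoryl)acetate F6. Horner–Wadsworth–Emmons reaction of F6 with enal 15 (LiCl, iPr2NEt, MeCN) forms C2''=C3'' and should give 19 directly.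

**Further compounds**

F1 | step 11 | (2E,4S,5S,6E)-5-hydroxyocta-2,6-dien-4-yl prop-2-enoate | C/C=C/[C@H](OC(=O)C=C)[C@@H](O)/C=C/C
F2 | step 11 | (5S,6S)-5-hydroxy-6-[(1E)-prop-1-en-1-yl]-5,6-dihydro-2H-pyran-2-one | C/C=C/[C@@H]1OC(=O)C=C[C@@H]1O
F3 | step 1 | (4S,5S)-4,5-diethynyl-2,2-dimethyl-1,3-dioxolane | C#C[C@@H]1OC(C)(C)O[C@H]1C#C
F4 | step 1 | (4S,5S)-2,2-dimethyl-4,5-di(prop-1-yn-1-yl)-1,3-dioxolane | CC#C[C@@H]1OC(C)(C)O[C@H]1C#CC
F5 | step 1 | (4S,5S)-octa-2,6-diyne-4,5-diol | CC#C[C@H](O)[C@@H](O)C#CC
F6 | step 10 | (2E,4S,5S,6E)-5-{[(2E)-octa-2,7-dienoyl]oxy}octa-2,6-dien-4-yl 2-(diethoxyphosphoryl)acetate | C/C=C/[C@H](OC(=O)/C=C/CCCC=C)[C@@H](OC(=O)CP(=O)(OCC)OCC)/C=C/C
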